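The meeting opened on the time of reading, 2.5 h, and asked how much of the charge would still be on its way by then.

| flask | starting material | free catalyst | temperature | remark | time |
|---|---|---|---|---|---|
| north-east | 0.28 M | 0.54 mM | 105 °C | run made earlier |  |
| north | 0.44 M | 0.54 mM | 122 °C | run made earlier |  |
| south | 0.20 M | 1.1 mM | 105 °C | run made earlier |  |
| theta | 0.20 M | 0.54 mM | 135 °C |  | 2.5 h |
| gamma | 0.20 M | 0.54 mM | 110 °C |  | 2.5 h |

north-east run (percent of the starting material charged)

| time / h | side product / % | over-reaction product / % | target / % | starting material / % | isomer of the product / % |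
|---|---|---|---|---|---|
| 0.417 | 0 | 10 | 36 | 51 | 3 |
| 0.833 | 0 | 24 | 40 | 26 | 5 |
| 1.33 | 1 | 47 | 37 | 12 | 7 |
| 1.50 | 3 | 52 | 28 | 8 | 9 |
| 2.00 | 2 | 66 | 23 | 5 | 12 |
| 2.50 | 0 | 69 | 12 | 2 | 15 |

north run (percent of the starting material charged)

| time / min | side product / % | over-reaction product / % | target / % | starting material / % | isomer of the product / % |
|---|---|---|---|---|---|
| 6.00 | 1 | 4 | 23 | 70 | 3 |
| 12.0 | 1 | 16 | 29 | 48 | 5 |
| 15.0 | 3 | 19 | 32 | 46 | 4 |
| 30.0 | 3 | 51 | 25 | 18 | 6 |
| 50.0 | 2 | 74 | 10 | 6 | 7 |
| 80.0 | 1 | 85 | 2 | 0 | 10 |

south run (percent of the starting material charged)

| time / h | side product / % | over-reaction product / % | target / % | starting material / % | isomer of the product / % |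
|---|---|---|---|---|---|
| 0.500 | 1 | 19 | 52 | 21 | 7 |
| 1.00 | 2 | 43 | 37 | 5 | 12 |
| 1.50 | 1 | 59 | 22 | 0 | 22 |
| 2.00 | 1 | 65 | 11 | 0 | 19 |
| 2.50 | 0 | 72 | 9 | 4 | 24 |

(scatter of a reading: 2 percentage points)



- which of these there is most of at the end, counted by the starting material in it, theta (side product / target / over-reaction product / isomer of the product)
- which of these there is most of at the end, counted by the starting material in it, gamma (side product / target / over-reaction product / isomer of the product)
- amount of the one of these that there is most of at the end, in percent of the starting material charged, theta
- amount of the one of these that there is most of at the end, in percent of the starting material charged, gamma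

The chair proposed counting what is left, not what is made, and getting over-reaction product by subtraction. One chemist read the loss of starting material as first order (pseudo-first-order at a fixed catalyst charge): 1.58 h⁻¹ in the north-east run and 3.40 h⁻¹ in the north run. Interpolating the logarithm by temperature, with the different amounts of starting material in the two runs set aside, gave 1.98 h⁻¹ for gamma, and extending it gave 6.08 h⁻¹ for theta.

A second chemist noted that two steps in series with one shared constant put the target peak at 36.8%. The highest target readings were 40% in the north-east run and a lower 32% in the north run, each with its scatter. Interpolated by temperature to gamma they give a reading of 37.6%, close to that figure, so she proposed to treat the two steps in gamma as sharing one constant.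

The meeting then adopted the chain number, the constant times the time of reading, 4.96 for gamma. For such a pair, the fraction left in starting material plus target is one plus that number, times e to its negative. That leaves 4.19% in gamma. Subtracting the last north-east isomer and side product readings gave 80.8% over-reaction product. For theta the same form was simply assumed, as no run stands at that temperature: its number of 15.2 reckons <0.001% left, and the last north isomer and side product readings then gave 89.0%.

The forecast named over-reaction product in both flasks and stood at 90% for theta, where “Everything is consumed”, and 78% for gamma, against 89.0% and 80.8% in the meeting's own reckoning.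

The flasks give over-reaction product at 92.8% in theta and over-reaction product at 81.3% in gamma, and the forecast held.

    starting material + free catalyst → free catalyst + target (k = 0.998 L mol⁻¹ s⁻¹, Ea = 54.0 kJ mol⁻¹)
    starting material → side product (k = 5.62 × 10⁻⁶ s⁻¹, Ea = 119 kJ mol⁻¹)
    free catalyst → spent catalyst (k = 2.10 × 10⁻⁷ s⁻¹, Ea = 128 kJ mol⁻¹)
    target → over-reaction product (k = 4.34 × 10⁻⁴ s⁻¹, Ea = 107 kJ mol⁻¹)
    target + free catalyst ⇌ isomer of the product + free catalyst, rate k5*[free catalyst]*[target] forward; the back reaction follows from the equilibrium constant (K = 2.01, k = 0.145 L mol⁻¹ s⁻¹, Ea = 77.0 kJ mol⁻¹, ΔH = 16.0 kJ mol⁻¹)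
    (constants at 110 °C)

In gamma, target is made 1.52 times as fast as it is used up at 0.350 h, each step taken net, but that ratio is 0.215 at 2.50 h, so the reading falls on the tail, with 5.78% in starting material plus target against the 4.19% reckoned. For the neighbour flask, gamma read at 1.0 h, the chain number is 1.98 and the fraction reckoned left in starting material plus target 41.1%; computed, that flask holds 14.1% starting material and 29.3% target, together 43.4%.

The readings were generated by integration on assumed constants; noise was put on by code.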